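**Retrosynthetic overview**
1. The target (isochromen-1-one locants; side chain C1′–C11′ counted from C3) comes from a diynyl bis(benzyl ether) lactone. One hydrogenation saturates both C≡C bonds and frees both phenols.
2. Key disconnection: side-chain bond C2′–C3′. The acetylide carbon C3′ of a C9 methoxy-diyne opens a temporary oxetane (O2–C3–C1′–C2′) at C2′, and the released O2 closes the lactone on an ortho ester carbon (C1).
3. Enabling feature: O2 on C3 is 1,3-related to C2′, so O2, C3, C1′ and C2′ can be tied into a strained four-membered ring that masks O2, activates C2′ and carries the C3 configuration. C1 on C8a lies ortho to the C4a–C4 arm, so the freed O2 closes the six-membered ring O2–C3–C4–C4a–C8a–C1.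
4. The oxetane ester comes from a purchased resorcinol-type aryl bromide and (S)-epichlorohydrin, followed by one-carbon ring expansion (inserting C2′), bromination and carboxylation. The methoxy-diyne comes from hexa-1,5-diyne and (S)-propylene oxide, followed by O-methylation.
5. Ring order: benzene ring bought → oxirane → oxetane (temporary) → δ-lactone (formed as the oxetane is consumed).

Key step: step 7

Remark: the CIP descriptor at C3 changes between intermediates only because substituent priorities change. The C3–O bond is never broken after it is bought with (S)-epichlorohydrin.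

**Step 1**
Reactants: 1 hexa-1,5-diyne; 2 (S)-2-methyloxirane
Product: 4 (2S)-nona-4,8-diyn-2-ol, via lithium hexa-1,5-diyn-1-ide 3 (not isolated)
Conditions: 1 (3 equiv), n-BuLi (1 equiv), THF, −78 °C; BF3·OEt2; then 2, −78 °C; aq NH4Cl
Reagents that add atoms: none
Why: In this Yamaguchi–Hirao alkynylation the monolithiated diyne (diyne in excess to suppress double reaction) opens the BF3-activated epoxide by SN2 at its CH2 carbon, so the C–O stereocentre of 2 passes unchanged into 4.

**Step 2**
Reactants: 4 (2S)-nona-4,8-diyn-2-ol
Product: 5 (8S)-8-methoxynona-1,5-diyne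
Conditions: NaH, MeI, THF, 0 °C → rt
Reagents that add atoms: iodomethane CI
Why: In this Williamson ether synthesis NaH in THF deprotonates the alcohol much faster than the terminal alkyne, and O-methylation does not touch the stereocentre.

**Step 3**
Reactants: 6 1,3-bis(benzyloxy)-5-bromobenzene; 7 (S)-2-(chloromethyl)oxirane
Product: 10 (2S)-2-{[3,5-bis(benzyloxy)phenyl]methyl}oxirane, via arylmagnesium bromide 8 (not isolated), via chlorohydrin 9 (not isolated)
Conditions: Mg, THF, reflux; CuI (10 mol %), 7, −40 → 0 °C; aq NH4Cl; crude 9: aq NaOH, THF, rt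
Reagents that add atoms: none
Why: Copper-catalysed Grignard opening of epichlorohydrin at the epoxide CH2 is followed by base-induced intramolecular Williamson closure onto the CH2Cl carbon, and the C–O bond at the stereocentre stays intact throughout.

**Step 4**
Reactants: 10 (2S)-2-{[3,5-bis(benzyloxy)phenyl]methyl}oxirane
Product: 11 (2S)-2-{[3,5-bis(benzyloxy)phenyl]methyl}oxetane
Conditions: Me3S(O)I, KOt-Bu, t-BuOH, 70 °C
Reagents that add atoms: trimethylsulfoxonium iodide C[S+](C)(C)=O.[I-]
Why: In this Corey–Chaykovsky-type epoxide-to-oxetane ring expansion the sulfoxonium methylide opens the epoxide at its CH2 and the resulting alkoxide displaces DMSO in a 4-exo-tet closure, a known stereoretentive one-carbon insertion that places C2′ in the ring.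

**Step 5**
Reactants: 11 (2S)-2-{[3,5-bis(benzyloxy)phenyl]methyl}oxetane
Product: 12 (2S)-2-{[3,5-bis(benzyloxy)-2-bromophenyl]methyl}oxetane
Conditions: NBS (1.0 equiv), MeCN, 0 °C, dark
Reagents that add atoms: N-bromosuccinimide O=C1CCC(=O)N1Br
Why: Electrophilic aromatic bromination of 5-alkylresorcinol diethers goes para to one alkoxy group and next to the alkyl arm, because the site between the two benzyloxy groups is more crowded, and the near-neutral polar medium spares the oxetane and the benzylic C–H bonds.

**Step 6**
Reactants: 12 (2S)-2-{[3,5-bis(benzyloxy)-2-bromophenyl]methyl}oxetane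
Product: 14 methyl 2,4-bis(benzyloxy)-6-{[(2S)-oxetan-2-yl]methyl}benzoate, via aryllithium 13 (not isolated)
Conditions: n-BuLi, THF, −78 °C; cannulated into ClCO2Me (excess), −78 °C → rt
Reagents that add atoms: methyl chloroformate COC(=O)Cl
Why: Bromine–lithium exchange outruns deprotonation at −78 °C, inverse addition to excess chloroformate gives the hindered ester without over-addition, and an oxetane is inert to organolithiums in the absence of a Lewis acid.

**Step 7**
Reactants: 5 (8S)-8-methoxynona-1,5-diyne; 14 methyl 2,4-bis(benzyloxy)-6-{[(2S)-oxetan-2-yl]methyl}benzoate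
Product: 17 (3R)-6,8-bis(benzyloxy)-3-[(10S)-10-methoxyundeca-3,7-diyn-1-yl]-3,4-dihydro-1H-isochromen-1-one, via lithium acetylide 15 (not isolated), via hydroxy ester 16 (not isolated)
Conditions: 5 (1.8 equiv), n-BuLi, THF, −78 °C; BF3·OEt2; 14, −78 °C; then MeOH, K2CO3, −78 °C → rt
Reagents that add atoms: none
Why: n-BuLi turns 5 into acetylide 15, BF3 coordinates the oxetane oxygen of 14, and the acetylide carbon attacks the unsubstituted O–CH2 carbon (C2′) by SN2, forming the C2′–C3′ bond and releasing the strain of the four-membered ring; this is the BF3-promoted acetylide opening of oxetanes, the four-ring counterpart of the Yamaguchi–Hirao epoxide alkynylation and a known reaction type for 2-substituted oxetanes. The methanol quench destroys surplus acetylide before any lactone exists and frees the C3 hydroxyl of 16, which under K2CO3 catalysis attacks the ortho ester carbonyl in a 6-exo-trig acyl substitution and expels methanol, as in the lactonisations that follow toluate-anion additions to aldehydes. No new stereocentre is created: the C3–O bond is never broken, so the (S)-oxetane centre appears as (3R) in 17 only through a change of CIP priorities, and C10′ is a spectator. Regioselectivity (CH2 against the substituted CH of the oxetane) is secured by sterics in the SN2 transition state, and chemoselectivity (oxetane against ester) by the doubly ortho-substituted, twisted benzoate, the mild alkynyl nucleophile and the low temperature. In one flask the two fragments are joined, the temporary ring is exchanged for the lactone ring of the target, and the complete carbon skeleton with both stereocentres is in place.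

**Step 8**
Reactants: 17 (3R)-6,8-bis(benzyloxy)-3-[(10S)-10-methoxyundeca-3,7-diyn-1-yl]-3,4-dihydro-1H-isochromen-1-one
Product: 18 (3R)-6,8-dihydroxy-3-[(10S)-10-methoxyundecyl]-3,4-dihydro-1H-isochromen-1-one
Conditions: H2 (1 atm), 10 % Pd/C, EtOAc/EtOH, rt
Reagents that add atoms: none
Why: Heterogeneous catalytic hydrogenation saturates both alkynes and hydrogenolyses both aryl benzyl ethers in one operation, while the homobenzylic lactone C3–O bond, the alkyl methyl ether and both stereocentres are not affected.

**Compound list**
1 | hexa-1,5-diyne | C#CCCC#C | starting material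
2 | (S)-2-methyloxirane [(S)-propylene oxide] | C[C@H]1CO1 | starting material
3 | lithium hexa-1,5-diyn-1-ide | [Li]C#CCCC#C | intermediate
4 | (2S)-nona-4,8-diyn-2-ol | C[C@H](O)CC#CCCC#C | intermediate
5 | (8S)-8-methoxynona-1,5-diyne | CO[C@@H](C)CC#CCCC#C | intermediate
6 | 1,3-bis(benzyloxy)-5-bromobenzene | Brc1cc(OCc2ccccc2)cc(OCc2ccccc2)c1 | starting material
7 | (S)-2-(chloromethyl)oxirane [(S)-epichlorohydrin] | ClC[C@@H]1CO1 | starting material
8 | [3,5-bis(benzyloxy)phenyl]magnesium bromide | Br[Mg]c1cc(OCc2ccccc2)cc(OCc2ccccc2)c1 | intermediate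
9 | (2S)-1-[3,5-bis(benzyloxy)phenyl]-3-chloropropan-2-ol | ClC[C@@H](O)Cc1cc(OCc2ccccc2)cc(OCc2ccccc2)c1 | intermediate
10 | (2S)-2-{[3,5-bis(benzyloxy)phenyl]methyl}oxirane | c1ccccc1COc1cc(C[C@H]2CO2)cc(OCc2ccccc2)c1 | intermediate
11 | (2S)-2-{[3,5-bis(benzyloxy)phenyl]methyl}oxetane | c1ccccc1COc1cc(C[C@H]2CCO2)cc(OCc2ccccc2)c1 | intermediate
12 | (2S)-2-{[3,5-bis(benzyloxy)-2-bromophenyl]methyl}oxetane | Brc1c(C[C@H]2CCO2)cc(OCc2ccccc2)cc1OCc1ccccc1 | intermediate
13 | {2,4-bis(benzyloxy)-6-{[(2S)-oxetan-2-yl]methyl}phenyl}lithium | [Li]c1c(C[C@H]2CCO2)cc(OCc2ccccc2)cc1OCc1ccccc1 | intermediate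
14 | methyl 2,4-bis(benzyloxy)-6-{[(2S)-oxetan-2-yl]methyl}benzoate | COC(=O)c1c(C[C@H]2CCO2)cc(OCc2ccccc2)cc1OCc1ccccc1 | intermediate
15 | lithium (8S)-8-methoxynona-1,5-diyn-1-ide | [Li]C#CCCC#CC[C@H](C)OC | intermediate
16 | methyl 2,4-bis(benzyloxy)-6-[(2R,12S)-2-hydroxy-12-methoxytrideca-5,9-diyn-1-yl]benzoate | COC(=O)c1c(C[C@H](O)CCC#CCCC#CC[C@H](C)OC)cc(OCc2ccccc2)cc1OCc1ccccc1 | intermediate
17 | (3R)-6,8-bis(benzyloxy)-3-[(10S)-10-methoxyundeca-3,7-diyn-1-yl]-3,4-dihydro-1H-isochromen-1-one | CO[C@@H](C)CC#CCCC#CCC[C@@H]1Cc2cc(OCc3ccccc3)cc(OCc3ccccc3)c2C(=O)O1 | intermediate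
18 | (3R)-6,8-dihydroxy-3-[(10S)-10-methoxyundecyl]-3,4-dihydro-1H-isochromen-1-one (CNP0242607.1) | CO[C@@H](C)CCCCCCCCC[C@@H]1Cc2cc(O)cc(O)c2C(=O)O1 | target

**Step count**
Total step count: 8. Longest linear sequence: 6 (steps 3–8).

**Steps most likely to fail**

Step 7. The neighbouring ester carbonyl may open the BF3-activated oxetane at its substituted carbon before the acetylide arrives, which erodes the C3 configuration, or the acetylide may add to the ester.
- The fallback sets out from 14 and separates ring opening from C–C bond formation.
- Magnesium iodide etherate (toluene/Et2O, 0 °C → rt) should open the oxetane at its O–CH2 carbon, and the magnesium alkoxide should lactonise to (3S)-6,8-bis(benzyloxy)-3-(2-iodoethyl)-3,4-dihydro-1H-isochromen-1-one F1.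
- The same side-chain bond is then made on the closed lactone by a Sonogashira coupling of the unactivated primary alkyl iodide with alkyne 5 (Pd/N-heterocyclic carbene, CuI, Cs2CO3, DMF/Et2O, 45 °C).
- This returns to the route at 17.

Step 4. The base may isomerise the benzylic epoxide to an allylic alcohol, or the sequence may stall after the first ylide addition.
- The fallback sets out from 6 and brings the four-membered ring in ready-made.
- Grignard reagent 8 is coupled under copper catalysis (Li2CuCl4, THF, −20 → 0 °C) with commercial (R)-oxetan-2-ylmethyl 4-methylbenzenesulfonate (Cc1ccc(cc1)S(=O)(=O)OC[C@H]1CCO1).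
- Substitution takes place at the exocyclic CH2, so the stereocentre is not touched.
- This returns to the route at 11 and bypasses 9 and 10.

Step 6. A proton may transfer from a benzylic O–CH2 group to the aryllithium, leading to Wittig rearrangement, or the aryllithium may over-add to the new ester.
- The fallback sets out from 12 and avoids carbanions altogether.
- It is a palladium-catalysed methoxycarbonylation (Pd(OAc)2, Xantphos, CO, MeOH, Et3N, toluene, 90 °C).
- This returns to the route at 14.

**Further compounds**
F1 | step 7 | (3S)-6,8-bis(benzyloxy)-3-(2-iodoethyl)-3,4-dihydro-1H-isochromen-1-one | ICC[C@@H]1Cc2cc(OCc3ccccc3)cc(OCc3ccccc3)c2C(=O)O1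
F0 | step 4 | none | none
F0 | step 6 | none | none
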